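**Strategy.** Everything rests on cutting ring C, the dihydrobenzofuran that carries the 3,5-dihydroxyphenyl group, at O1–C7a and C3–C3a. Its O1–C2–C3 unit with both aryl groups is then an enantiopure E-stilbene oxide, and its benzo ring, which has H at C7 and a carbon substituent at C4, is a 3-bromo-5-methoxybenzyne. One insertion step makes both bonds, closes the furan ring, sets C3 trans to the epoxide-derived C2 and leaves bromine at C4. The precursors are an ortho-silylaryl triflate and a (2S,3S)-oxirane whose 4-triflyloxyphenyl group dictates which C–O bond breaks. Coupling, epoxidation and the same insertion, repeated twice, then add rings B and A.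

Key step: step 7

Abbreviations and labels: OTf = trifluoromethanesulfonyloxy; Bpin = 4,4,5,5-tetramethyl-1,3,2-dioxaborolan-2-yl. Ring C = benzofuran with the 3,5-dioxygenated phenyl group at C3; ring B = central benzofuran; ring A = benzofuran that finally carries the styryl group. Each ring is numbered O1, C2, C3, C3a, C4–C7, C7a. Target configuration: ring A 2R,3R; ring B 2S,3S; ring C 2R,3R (all trans).

Remark: with E-stilbenes the D-fructose-derived ketone gives (R,R)-oxiranes, so rings C and A need the L-fructose-derived ketone and ring B the D-ketone. C2 keeps its geometry in each insertion; its descriptor changes (S in the oxirane, R in the benzofuran, or the reverse) only because the ranking of its substituents changes.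

Remark: aryne 13 is a transient species that fluoride generates from 5 each time it is needed (steps 7, 10 and 13); it carries one number, given in step 7 where it first forms.

Assumption: the three 4-OTf-phenyl groups are carried as masked phenols to the last step; this avoids a triflate-to-ether exchange and keeps every O1–C2 benzylic ether resistant to ionisation.

Step 1
Reactants: 1 2,6-dibromo-4-methoxyphenol
Product: 2 (2,6-dibromo-4-methoxyphenoxy)trimethylsilane
Conditions: (Me3Si)2NH, THF, 70 °C; evaporate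
Reagents that add atoms: hexamethyldisilazane, C[Si](C)(C)N[Si](C)(C)C
Why: O-Silylation of a phenol with a silazane is clean and gives only ammonia as by-product, so the moisture-sensitive silyl ether can be used crude.

Step 2
Reactants: 2 (2,6-dibromo-4-methoxyphenoxy)trimethylsilane
Product: 5 2-bromo-4-methoxy-6-(trimethylsilyl)phenyl trifluoromethanesulfonate, via (2-bromo-6-lithio-4-methoxyphenoxy)trimethylsilane 3 (not isolated), via lithium 2-bromo-4-methoxy-6-(trimethylsilyl)phenoxide 4 (not isolated)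
Conditions: n-BuLi (1.05 equiv), THF, −100 °C; then Tf2O, −100 → 20 °C
Reagents that add atoms: trifluoromethanesulfonic anhydride, O=S(=O)(OS(=O)(=O)C(F)(F)F)C(F)(F)F
Why: Bromine–lithium exchange at one of the two equivalent ortho bromines triggers a 1,3-O-to-C silyl shift (retro-Brook rearrangement) driven by phenoxide formation, and O-triflation of that phenoxide in the same flask is the standard entry to ortho-silylaryl triflates.

Step 3
Reactants: 6 4-hydroxybenzaldehyde
Product: 7 4-formylphenyl trifluoromethanesulfonate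
Conditions: Tf2O, pyridine, CH2Cl2, 0 °C
Reagents that add atoms: trifluoromethanesulfonic anhydride, O=S(=O)(OS(=O)(=O)C(F)(F)F)C(F)(F)F
Why: O-Sulfonylation of a phenol with Tf2O and pyridine is fast at 0 °C and leaves the aldehyde untouched.

Step 4
Reactants: 7 4-formylphenyl trifluoromethanesulfonate; 8 diethyl (3,5-dimethoxybenzyl)phosphonate
Product: 9 4-[(E)-2-(3,5-dimethoxyphenyl)ethenyl]phenyl trifluoromethanesulfonate
Conditions: NaH, THF, 0 °C (8 first); then 7, 0 → 25 °C
Reagents that add atoms: none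
Why: The Horner–Wadsworth–Emmons reaction of a benzylic phosphonate with an aromatic aldehyde gives the E-stilbene, and the stabilised carbanion does not attack the aryl triflate.

Step 5
Reactants: 9 4-[(E)-2-(3,5-dimethoxyphenyl)ethenyl]phenyl trifluoromethanesulfonate
Product: 10 4-[(2S,3S)-3-(3,5-dimethoxyphenyl)oxiran-2-yl]phenyl trifluoromethanesulfonate
Conditions: 1,2:4,5-di-O-isopropylidene-β-L-erythro-2,3-hexodiulo-2,6-pyranose (30 mol%), KHSO5 (Oxone), K2CO3, Bu4NHSO4, MeCN/(MeO)2CH2/aq. Na2B4O7 buffer, 0 °C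
Reagents that add atoms: potassium peroxymonosulfate, [K+].[O-]S(=O)(=O)OO
Why: Shi epoxidation through the spiro transition state of the chiral dioxirane sets both oxirane carbons from one alkene face, the L-fructose-derived ketone giving the (S,S)-epoxide, and the electron-poor triflate-bearing ring should keep the product stable to the basic medium and to silica.

Step 6
Reactants: 7 4-formylphenyl trifluoromethanesulfonate; 11 bis(4,4,5,5-tetramethyl-1,3,2-dioxaborolan-2-yl)methane
Product: 12 4-[(E)-2-(4,4,5,5-tetramethyl-1,3,2-dioxaborolan-2-yl)ethenyl]phenyl trifluoromethanesulfonate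
Conditions: lithium 2,2,6,6-tetramethylpiperidide (LiTMP), THF, 0 °C (11 first); then 7, −78 → 20 °C
Reagents that add atoms: none
Why: In this boron-Wittig olefination the lithiated geminal diboronate adds to the aldehyde and syn elimination of the boron–oxygen pair gives the E-alkenyl boronate, the aryl triflate being inert at −78 °C.

Step 7
Reactants: 10 4-[(2S,3S)-3-(3,5-dimethoxyphenyl)oxiran-2-yl]phenyl trifluoromethanesulfonate; 5 2-bromo-4-methoxy-6-(trimethylsilyl)phenyl trifluoromethanesulfonate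
Product: 14 4-[(2R,3R)-4-bromo-3-(3,5-dimethoxyphenyl)-6-methoxy-2,3-dihydro-1-benzofuran-2-yl]phenyl trifluoromethanesulfonate, via 3-bromo-5-methoxybenzyne 13 (not isolated)
Conditions: CsF (3 equiv), MeCN, 25 °C; 5 (1.5 equiv) added over 2 h
Reagents that add atoms: none
Why: Fluoride-induced 1,2-elimination of 5 gives aryne 13; the epoxide oxygen adds to the aryne carbon remote from bromine, the strained aryl-oxonium betaine breaks its C–O bond at the 3,5-dimethoxybenzylic carbon, and the ortho aryl anion collapses on that cation. The closest known reaction is the insertion of arynes from ortho-silylaryl triflates into a benzylic C–O bond of aryl epoxides such as styrene oxide, which gives 2,3-dihydrobenzofurans. The one ring formed, the dihydrofuran of ring C, closes by C3–C3a bond formation as a five-membered ion-pair recombination, formally a 5-endo closure that is open only to this stepwise cationic path and not to a concerted displacement. C2 is never touched and keeps the configuration set by the Shi epoxidation, while the new centre C3 is set trans to the C2 aryl group because the planar cation is captured anti to that group, which is also the more stable arrangement. Two regioselectivities are needed: oxygen must add to the aryne carbon remote from bromine, which the 3-bromo substituent secures by placing the aryl anion next to C–Br (it outweighs the weak opposite bias of the 5-methoxy group), and the C–O bond remote from the triflate-bearing ring must break, which is secured because a 4-triflyloxybenzyl cation is far less stable than a 3,5-dimethoxybenzyl cation. The triflate is inert to CsF in MeCN and also makes the epoxide robust enough to be handled.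

Step 8
Reactants: 14 ring C bromide; 12 4-[(E)-2-(Bpin)ethenyl]phenyl trifluoromethanesulfonate
Product: 15 ring C stilbene 4-[(E)-2-{(2R,3R)-3-(3,5-dimethoxyphenyl)-6-methoxy-2-(4-OTf-phenyl)-2,3-dihydro-1-benzofuran-4-yl}ethenyl]phenyl trifluoromethanesulfonate
Conditions: Pd2(dba)3 (2.5 mol%), P(t-Bu)3 (6 mol%), KF (3 equiv), THF, 25–45 °C
Reagents that add atoms: none
Why: Suzuki–Miyaura coupling with the monoligated zerovalent palladium–P(t-Bu)3 catalyst in an ether solvent inserts into the aryl C–Br bond and leaves aryl triflates alone, and the alkenyl boronate transfers its E-geometry unchanged.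

Step 9
Reactants: 15 ring C stilbene
Product: 16 ring C epoxide 4-[(2R,3R)-3-{(2R,3R)-3-(3,5-dimethoxyphenyl)-6-methoxy-2-(4-OTf-phenyl)-2,3-dihydro-1-benzofuran-4-yl}oxiran-2-yl]phenyl trifluoromethanesulfonate
Conditions: 1,2:4,5-di-O-isopropylidene-β-D-erythro-2,3-hexodiulo-2,6-pyranose (30–50 mol%), KHSO5 (Oxone), K2CO3, Bu4NHSO4, MeCN/(MeO)2CH2/aq. Na2B4O7 buffer, 0 °C
Reagents that add atoms: potassium peroxymonosulfate, [K+].[O-]S(=O)(=O)OO
Why: Shi epoxidation is reagent-controlled, so the D-fructose-derived ketone should deliver the (R,R)-oxirane needed for ring B independently of the ring C centres, and the stilbene is the most readily oxidised site in the substrate.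

Step 10
Reactants: 16 ring C epoxide; 5 2-bromo-4-methoxy-6-(trimethylsilyl)phenyl trifluoromethanesulfonate
Product: 17 ring B–ring C bromide [ring B (2S,3S)-4-bromo-6-methoxy-2-(4-OTf-phenyl) joined from C3 to C4 of ring C (2R,3R)]
Conditions: CsF (3 equiv), MeCN, 25 °C; 5 (1.5 equiv) added over 2 h
Reagents that add atoms: none
Why: Aryne 13, released from 5 by fluoride as in step 7, inserts into the benzylic C–O bond of the aryl epoxide under the same controls: oxygen adds remote from bromine, the oxonium opens at the carbon bearing the 3,5-dioxygenated aryl group of ring C and not at the 4-OTf-benzylic carbon, C2 of ring B keeps the epoxide configuration and C3 forms trans to it.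

Step 11
Reactants: 17 ring B–ring C bromide; 12 4-[(E)-2-(Bpin)ethenyl]phenyl trifluoromethanesulfonate
Product: 18 ring B–ring C stilbene [17 with (E)-2-(4-OTf-phenyl)ethenyl in place of bromine at C4 of ring B]
Conditions: Pd2(dba)3 (2.5 mol%), P(t-Bu)3 (6 mol%), KF (3 equiv), THF, 25–45 °C
Reagents that add atoms: none
Why: The same bromide-selective Suzuki–Miyaura coupling as in step 8 applies, since the three aryl triflates are inert to the zerovalent palladium–P(t-Bu)3 catalyst in THF.

Step 12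
Reactants: 18 ring B–ring C stilbene
Product: 19 ring B–ring C epoxide [18 with the alkene converted into the trans (2S,3S)-oxirane]
Conditions: 1,2:4,5-di-O-isopropylidene-β-L-erythro-2,3-hexodiulo-2,6-pyranose (30–50 mol%), KHSO5 (Oxone), K2CO3, Bu4NHSO4, MeCN/(MeO)2CH2/aq. Na2B4O7 buffer, 0 °C
Reagents that add atoms: potassium peroxymonosulfate, [K+].[O-]S(=O)(=O)OO
Why: Shi epoxidation with the L-fructose-derived ketone should give the (S,S)-oxirane needed for ring A under reagent control, as in step 5.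

Step 13
Reactants: 19 ring B–ring C epoxide; 5 2-bromo-4-methoxy-6-(trimethylsilyl)phenyl trifluoromethanesulfonate
Product: 20 ring A–B–C bromide [ring A (2R,3R)-4-bromo-6-methoxy-2-(4-OTf-phenyl) joined from C3 to C4 of ring B (2S,3S) joined from C3 to C4 of ring C (2R,3R)]
Conditions: CsF (3 equiv), MeCN, 25 °C; 5 (2 equiv) added over 2 h
Reagents that add atoms: none
Why: Aryne 13, released once more from 5 by fluoride, inserts into the benzylic C–O bond of the aryl epoxide a third time with unchanged electronic bias (3,5-dioxygenated aryl against 4-OTf-phenyl), so ring A should form with C2 retained from the oxirane, C3 trans to it and bromine at C4.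

Step 14
Reactants: 20 ring A–B–C bromide
Product: 21 pentaphenol [20 with OH in place of all five OMe groups; Br and three OTf kept]
Conditions: BBr3 (15 equiv), CH2Cl2, −78 → 0 °C; then MeOH, H2O
Reagents that add atoms: none
Why: Lewis acid ether cleavage by BBr3 removes aryl methyl groups by bromide attack on the complexed O-methyl group while aryl triflates and the aryl bromide are inert, no acid-sensitive stilbene is present yet, and the 4-OTf-phenyl groups disfavour ionisation of the three O1–C2 benzylic ethers.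

Step 15
Reactants: 21 pentaphenol
Product: 22 pentaacetate of 21
Conditions: Ac2O, pyridine, DMAP (cat.), CH2Cl2, 0 → 25 °C
Reagents that add atoms: acetic anhydride, CC(=O)OC(C)=O
Why: Acylation of phenols with Ac2O and pyridine is quantitative and gives a neutral, chromatographable bromide for the palladium step.

Step 16
Reactants: 23 caffeic acid [(E)-3-(3,4-dihydroxyphenyl)prop-2-enoic acid]
Product: 25 4-ethenyl-1,2-phenylene diacetate, via 4-ethenylbenzene-1,2-diol 24 (not isolated)
Conditions: Et3N, DMF, 100 °C; then Ac2O, 0 → 25 °C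
Reagents that add atoms: acetic anhydride, CC(=O)OC(C)=O
Why: Base-mediated thermal decarboxylation of a 4-hydroxycinnamic acid proceeds through its quinone methide tautomer, and acetylation in the same flask traps the polymerisation-prone vinylcatechol.

Step 17
Reactants: 22 pentaacetate; 25 4-ethenyl-1,2-phenylene diacetate
Product: 26 heptaacetate tris(triflate) of the target [27 with OAc on the seven resorcinol-type and catechol oxygens and OTf on the three 4-oxygenated phenyl groups]
Conditions: Pd2(dba)3 (2.5 mol%), P(t-Bu)3 (6 mol%), Cy2NMe, 1,4-dioxane, 70 °C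
Reagents that add atoms: none
Why: The Mizoroki–Heck reaction of an aryl bromide with a styrene gives the E-1,2-diarylethene by syn insertion and syn β-hydride elimination, and the zerovalent palladium–P(t-Bu)3 catalyst in dioxane selects C–Br over C–OTf.

Step 18
Reactants: 26 heptaacetate tris(triflate)
Product: 27 target, ring A (2R,3R), ring B (2S,3S), ring C (2R,3R)
Conditions: Et4NOH (aq., 20 equiv), 1,4-dioxane, argon, 0 → 25 °C; then aq. AcOH
Reagents that add atoms: none
Why: Hydroxide cleaves aryl acetates at the acyl–oxygen bond and aryl triflates at the sulfur–oxygen bond, so every phenol oxygen stays on its ring and no stereocentre is involved (ester and sulfonate hydrolysis).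

**Compound list**

1 | 2,6-dibromo-4-methoxyphenol | COc1cc(Br)c(O)c(Br)c1 | starting material
2 | (2,6-dibromo-4-methoxyphenoxy)trimethylsilane | COc1cc(Br)c(O[Si](C)(C)C)c(Br)c1 | intermediate
3 | (2-bromo-6-lithio-4-methoxyphenoxy)trimethylsilane | COc1cc(Br)c(O[Si](C)(C)C)c([Li])c1 | intermediate
4 | lithium 2-bromo-4-methoxy-6-(trimethylsilyl)phenoxide | COc1cc(Br)c([O-])c([Si](C)(C)C)c1.[Li+] | intermediate
5 | 2-bromo-4-methoxy-6-(trimethylsilyl)phenyl trifluoromethanesulfonate | COc1cc(Br)c(OS(=O)(=O)C(F)(F)F)c([Si](C)(C)C)c1 | intermediate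
6 | 4-hydroxybenzaldehyde | O=Cc1ccc(O)cc1 | starting material
7 | 4-formylphenyl trifluoromethanesulfonate | O=Cc1ccc(OS(=O)(=O)C(F)(F)F)cc1 | intermediate
8 | diethyl (3,5-dimethoxybenzyl)phosphonate | CCOP(=O)(Cc1cc(OC)cc(OC)c1)OCC | starting material
9 | 4-[(E)-2-(3,5-dimethoxyphenyl)ethenyl]phenyl trifluoromethanesulfonate | COc1cc(/C=C/c2ccc(OS(=O)(=O)C(F)(F)F)cc2)cc(OC)c1 | intermediate
10 | 4-[(2S,3S)-3-(3,5-dimethoxyphenyl)oxiran-2-yl]phenyl trifluoromethanesulfonate | COc1cc(OC)cc(c1)[C@@H]2O[C@H]2c1ccc(OS(=O)(=O)C(F)(F)F)cc1 | intermediate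
11 | bis(4,4,5,5-tetramethyl-1,3,2-dioxaborolan-2-yl)methane | CC1(C)OB(CB2OC(C)(C)C(C)(C)O2)OC1(C)C | starting material
12 | 4-[(E)-2-(4,4,5,5-tetramethyl-1,3,2-dioxaborolan-2-yl)ethenyl]phenyl trifluoromethanesulfonate | CC1(C)OB(/C=C/c2ccc(OS(=O)(=O)C(F)(F)F)cc2)OC1(C)C | intermediate
13 | 3-bromo-5-methoxybenzyne | BrC1=CC(OC)=CC#C1 | intermediate
14 | 4-[(2R,3R)-4-bromo-3-(3,5-dimethoxyphenyl)-6-methoxy-2,3-dihydro-1-benzofuran-2-yl]phenyl trifluoromethanesulfonate (ring C bromide) | Brc1cc(OC)cc2c1[C@@H](c1cc(OC)cc(OC)c1)[C@H](c1ccc(OS(=O)(=O)C(F)(F)F)cc1)O2 | intermediate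
15 | 4-[(E)-2-{(2R,3R)-3-(3,5-dimethoxyphenyl)-6-methoxy-2-[4-(trifluoromethanesulfonyloxy)phenyl]-2,3-dihydro-1-benzofuran-4-yl}ethenyl]phenyl trifluoromethanesulfonate (ring C stilbene) | FC(F)(F)S(=O)(=O)Oc1ccc(/C=C/c2cc(OC)cc3c2[C@@H](c2cc(OC)cc(OC)c2)[C@H](c2ccc(OS(=O)(=O)C(F)(F)F)cc2)O3)cc1 | intermediate
16 | 4-[(2R,3R)-3-{(2R,3R)-3-(3,5-dimethoxyphenyl)-6-methoxy-2-[4-(trifluoromethanesulfonyloxy)phenyl]-2,3-dihydro-1-benzofuran-4-yl}oxiran-2-yl]phenyl trifluoromethanesulfonate (ring C epoxide) | FC(F)(F)S(=O)(=O)Oc1ccc([C@H]2O[C@@H]2c2cc(OC)cc3c2[C@@H](c2cc(OC)cc(OC)c2)[C@H](c2ccc(OS(=O)(=O)C(F)(F)F)cc2)O3)cc1 | intermediate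
17 | ring B–ring C bromide: ring B = (2S,3S)-4-bromo-6-methoxy-2-(4-OTf-phenyl)-2,3-dihydro-1-benzofuran, joined from its C3 to C4 of ring C = (2R,3R)-3-(3,5-dimethoxyphenyl)-6-methoxy-2-(4-OTf-phenyl)-2,3-dihydro-1-benzofuran | FC(F)(F)S(=O)(=O)Oc1ccc([C@H]2Oc3cc(OC)cc(Br)c3[C@@H]2c2cc(OC)cc3c2[C@@H](c2cc(OC)cc(OC)c2)[C@H](c2ccc(OS(=O)(=O)C(F)(F)F)cc2)O3)cc1 | intermediate
18 | ring B–ring C stilbene: 17 with (E)-2-(4-OTf-phenyl)ethenyl in place of bromine at C4 of ring B | FC(F)(F)S(=O)(=O)Oc1ccc([C@H]2Oc3cc(OC)cc(/C=C/c4ccc(OS(=O)(=O)C(F)(F)F)cc4)c3[C@@H]2c2cc(OC)cc3c2[C@@H](c2cc(OC)cc(OC)c2)[C@H](c2ccc(OS(=O)(=O)C(F)(F)F)cc2)O3)cc1 | intermediate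
19 | ring B–ring C epoxide: 18 with the alkene converted into the trans oxirane, both oxirane carbons S | FC(F)(F)S(=O)(=O)Oc1ccc([C@H]2Oc3cc(OC)cc([C@@H]4O[C@H]4c4ccc(OS(=O)(=O)C(F)(F)F)cc4)c3[C@@H]2c2cc(OC)cc3c2[C@@H](c2cc(OC)cc(OC)c2)[C@H](c2ccc(OS(=O)(=O)C(F)(F)F)cc2)O3)cc1 | intermediate
20 | ring A–B–C bromide: ring A = (2R,3R)-4-bromo-6-methoxy-2-(4-OTf-phenyl)-2,3-dihydro-1-benzofuran, joined from its C3 to C4 of ring B (2S,3S), which is joined from its C3 to C4 of ring C (2R,3R); rings B and C substituted as in 17 | FC(F)(F)S(=O)(=O)Oc1ccc([C@H]2Oc3cc(OC)cc([C@@H]4c5c(Br)cc(OC)cc5O[C@H]4c4ccc(OS(=O)(=O)C(F)(F)F)cc4)c3[C@@H]2c2cc(OC)cc3c2[C@@H](c2cc(OC)cc(OC)c2)[C@H](c2ccc(OS(=O)(=O)C(F)(F)F)cc2)O3)cc1 | intermediate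
21 | pentaphenol: 20 with OH in place of all five OMe groups | FC(F)(F)S(=O)(=O)Oc1ccc([C@H]2Oc3cc(O)cc([C@@H]4c5c(Br)cc(O)cc5O[C@H]4c4ccc(OS(=O)(=O)C(F)(F)F)cc4)c3[C@@H]2c2cc(O)cc3c2[C@@H](c2cc(O)cc(O)c2)[C@H](c2ccc(OS(=O)(=O)C(F)(F)F)cc2)O3)cc1 | intermediate
22 | pentaacetate of 21 | FC(F)(F)S(=O)(=O)Oc1ccc([C@H]2Oc3cc(OC(C)=O)cc([C@@H]4c5c(Br)cc(OC(C)=O)cc5O[C@H]4c4ccc(OS(=O)(=O)C(F)(F)F)cc4)c3[C@@H]2c2cc(OC(C)=O)cc3c2[C@@H](c2cc(OC(C)=O)cc(OC(C)=O)c2)[C@H](c2ccc(OS(=O)(=O)C(F)(F)F)cc2)O3)cc1 | intermediate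
23 | caffeic acid, (E)-3-(3,4-dihydroxyphenyl)prop-2-enoic acid | OC(=O)/C=C/c1ccc(O)c(O)c1 | starting material
24 | 4-ethenylbenzene-1,2-diol | C=Cc1ccc(O)c(O)c1 | intermediate
25 | 4-ethenyl-1,2-phenylene diacetate | C=Cc1ccc(OC(C)=O)c(OC(C)=O)c1 | intermediate
26 | heptaacetate tris(triflate): 27 with OAc at C6 of rings A, B and C, on the 3,5-dioxygenated phenyl group and on the catechol, and OTf on the three 4-oxygenated phenyl groups | FC(F)(F)S(=O)(=O)Oc1ccc([C@H]2Oc3cc(OC(C)=O)cc([C@@H]4c5c(/C=C/c6ccc(OC(C)=O)c(OC(C)=O)c6)cc(OC(C)=O)cc5O[C@H]4c4ccc(OS(=O)(=O)C(F)(F)F)cc4)c3[C@@H]2c2cc(OC(C)=O)cc3c2[C@@H](c2cc(OC(C)=O)cc(OC(C)=O)c2)[C@H](c2ccc(OS(=O)(=O)C(F)(F)F)cc2)O3)cc1 | intermediate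
27 | CNP0099535.1: ring A (2R,3R)-6-hydroxy-2-(4-hydroxyphenyl)-4-[(E)-2-(3,4-dihydroxyphenyl)ethenyl]-2,3-dihydro-1-benzofuran, joined from C3 to C4 of ring B (2S,3S)-6-hydroxy-2-(4-hydroxyphenyl)-2,3-dihydro-1-benzofuran, joined from C3 to C4 of ring C (2R,3R)-3-(3,5-dihydroxyphenyl)-6-hydroxy-2-(4-hydroxyphenyl)-2,3-dihydro-1-benzofuran | Oc1ccc([C@H]2Oc3cc(O)cc([C@@H]4c5c(/C=C/c6ccc(O)c(O)c6)cc(O)cc5O[C@H]4c4ccc(O)cc4)c3[C@@H]2c2cc(O)cc3c2[C@@H](c2cc(O)cc(O)c2)[C@H](c2ccc(O)cc2)O3)cc1 | target

**Step count.** Total: 18 steps. Longest linear sequence: 14 steps (3, 4, 5, 7, 8, 9, 10, 11, 12, 13, 14, 15, 17, 18).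

**Steps most likely to fail**

Step 7. The betaine may open at the wrong benzylic carbon, or the aryne may be consumed by oligomerisation or by fluoride and solvent before it meets the epoxide. The fallback sets out from 9 and returns at 14; it makes the two bonds one after the other by ionic chemistry. Stilbene 9 is epoxidised with 1,2:4,5-di-O-isopropylidene-β-D-erythro-2,3-hexodiulo-2,6-pyranose and KHSO5 to the enantiomeric oxirane 4-[(2R,3R)-3-(3,5-dimethoxyphenyl)oxiran-2-yl]phenyl trifluoromethanesulfonate F1. Friedel–Crafts opening with 5-bromoresorcinol in (CF3)2CHOH at 0–25 °C is expected at the 3,5-dimethoxybenzylic carbon with inversion and at C4 of the resorcinol (any C2-alkylated isomer is removed here), and should give 4-[(1S,2R)-2-(6-bromo-2,4-dihydroxyphenyl)-2-(3,5-dimethoxyphenyl)-1-hydroxyethyl]phenyl trifluoromethanesulfonate F2. Mitsunobu cyclodehydration (PPh3, DIAD, THF, 0 °C) closes O1–C2 with inversion to 4-[(2R,3R)-4-bromo-3-(3,5-dimethoxyphenyl)-6-hydroxy-2,3-dihydro-1-benzofuran-2-yl]phenyl trifluoromethanesulfonate F3, and MeI, K2CO3, acetone then gives 14. Because both carbons are inverted here while the insertion retains both, the enantiomeric epoxide is the correct entry.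

Step 13 (step 10 shares the risk in milder form). Ring closure at the cation-bearing carbon may be too slow beside the ortho-substituted ring B aryl group, so that the betaine is diverted to hydride shift (Meinwald-type ketone) or protonation. The fallback sets out from 18 and returns at 20 by the same two-bond ionic sequence. Epoxidation of 18 with the D-fructose-derived ketone and KHSO5 gives the diastereomeric oxirane with both oxirane carbons R, the (R,R)-oxirane of 18 F4. Friedel–Crafts opening with 5-bromoresorcinol in (CF3)2CHOH (inversion at the carbon attached to ring B) gives the ring-opened adduct carrying a (1R,2S)-1-(6-bromo-2,4-dihydroxyphenyl)-2-hydroxy-2-(4-OTf-phenyl)ethyl group at C4 of ring B F5. Mitsunobu cyclodehydration (PPh3, DIAD, THF) gives the ring A phenol, 20 with OH in place of OMe at C6 of ring A F6, and MeI, K2CO3, acetone returns to 20.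

Step 18. While the three sulfonates are hydrolysed in strong base, the catechol–stilbene polyphenolate may be oxidised by traces of air, or a benzofuran may open through a quinone methide once its 4-hydroxyphenyl group is free. The fallback sets out from 21 and returns at 27; it removes the triflates before any catechol or stilbene is present, so that the last step only cleaves acetates. Pentaphenol 21 is treated with Et4NOH in aqueous dioxane to give the octaphenol bromide, 21 with OH in place of the three OTf groups F7. Ac2O and pyridine give its octaacetate F8. A Mizoroki–Heck reaction with 25 (Pd(OAc)2, P(o-tol)3, Et3N, DMF, 90 °C; no sulfonate left to discriminate) gives the decaacetate of the target F9. Methanolysis with catalytic K2CO3 in MeOH at 0 °C under argon then gives 27.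

**Further compounds**

F1 | step 7 | 4-[(2R,3R)-3-(3,5-dimethoxyphenyl)oxiran-2-yl]phenyl trifluoromethanesulfonate | COc1cc(OC)cc(c1)[C@H]2O[C@@H]2c1ccc(OS(=O)(=O)C(F)(F)F)cc1
F2 | step 7 | 4-[(1S,2R)-2-(6-bromo-2,4-dihydroxyphenyl)-2-(3,5-dimethoxyphenyl)-1-hydroxyethyl]phenyl trifluoromethanesulfonate | Oc1cc(O)c([C@@H](c2cc(OC)cc(OC)c2)[C@H](O)c2ccc(OS(=O)(=O)C(F)(F)F)cc2)c(Br)c1
F3 | step 7 | 4-[(2R,3R)-4-bromo-3-(3,5-dimethoxyphenyl)-6-hydroxy-2,3-dihydro-1-benzofuran-2-yl]phenyl trifluoromethanesulfonate | Brc1cc(O)cc2c1[C@@H](c1cc(OC)cc(OC)c1)[C@H](c1ccc(OS(=O)(=O)C(F)(F)F)cc1)O2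
F4 | step 13 | (R,R)-oxirane of 18: diastereomer of 19 with both oxirane carbons R, rings B and C unchanged | FC(F)(F)S(=O)(=O)Oc1ccc([C@H]2Oc3cc(OC)cc([C@H]4O[C@@H]4c4ccc(OS(=O)(=O)C(F)(F)F)cc4)c3[C@@H]2c2cc(OC)cc3c2[C@@H](c2cc(OC)cc(OC)c2)[C@H](c2ccc(OS(=O)(=O)C(F)(F)F)cc2)O3)cc1
F5 | step 13 | ring-opened adduct: 17 with a (1R,2S)-1-(6-bromo-2,4-dihydroxyphenyl)-2-hydroxy-2-(4-OTf-phenyl)ethyl group in place of bromine at C4 of ring B | FC(F)(F)S(=O)(=O)Oc1ccc([C@H]2Oc3cc(OC)cc([C@H](c4c(Br)cc(O)cc4O)[C@H](O)c4ccc(OS(=O)(=O)C(F)(F)F)cc4)c3[C@@H]2c2cc(OC)cc3c2[C@@H](c2cc(OC)cc(OC)c2)[C@H](c2ccc(OS(=O)(=O)C(F)(F)F)cc2)O3)cc1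
F6 | step 13 | ring A phenol: 20 with OH in place of OMe at C6 of ring A | FC(F)(F)S(=O)(=O)Oc1ccc([C@H]2Oc3cc(OC)cc([C@@H]4c5c(Br)cc(O)cc5O[C@H]4c4ccc(OS(=O)(=O)C(F)(F)F)cc4)c3[C@@H]2c2cc(OC)cc3c2[C@@H](c2cc(OC)cc(OC)c2)[C@H](c2ccc(OS(=O)(=O)C(F)(F)F)cc2)O3)cc1
F7 | step 18 | octaphenol bromide: 21 with OH in place of the three OTf groups | Oc1ccc([C@H]2Oc3cc(O)cc([C@@H]4c5c(Br)cc(O)cc5O[C@H]4c4ccc(O)cc4)c3[C@@H]2c2cc(O)cc3c2[C@@H](c2cc(O)cc(O)c2)[C@H](c2ccc(O)cc2)O3)cc1
F8 | step 18 | octaacetate of F7 | CC(=O)Oc1ccc([C@H]2Oc3cc(OC(C)=O)cc([C@@H]4c5c(Br)cc(OC(C)=O)cc5O[C@H]4c4ccc(OC(C)=O)cc4)c3[C@@H]2c2cc(OC(C)=O)cc3c2[C@@H](c2cc(OC(C)=O)cc(OC(C)=O)c2)[C@H](c2ccc(OC(C)=O)cc2)O3)cc1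
F9 | step 18 | decaacetate of 27 | CC(=O)Oc1ccc([C@H]2Oc3cc(OC(C)=O)cc([C@@H]4c5c(/C=C/c6ccc(OC(C)=O)c(OC(C)=O)c6)cc(OC(C)=O)cc5O[C@H]4c4ccc(OC(C)=O)cc4)c3[C@@H]2c2cc(OC(C)=O)cc3c2[C@@H](c2cc(OC(C)=O)cc(OC(C)=O)c2)[C@H](c2ccc(OC(C)=O)cc2)O3)cc1
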